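**Retrosynthetic overview**
1. 28 ⇒ 27 ⇒ 26 ⇒ 25: desilylation, enolate methylation (C15) and conjugate reduction (C1) lead back to the α,β-unsaturated δ-lactone 25. 25 ⇒ β-hydroxy ketone 22 (Wittig annulation with Ph3P=C=C=O) ⇒ isoxazoline 20 (N–O cleavage).
2. Key disconnection 20 ⇒ open-chain nitrile oxide 19: one intramolecular [3+2] cycloaddition forms C1–C2 and O–C3 together. It closes the 14-membered carbocycle and a temporary 4,5-dihydroisoxazole ring.
3. Enabling feature: in the δ-lactone ring, the ring oxygen, C3, the ring CH2 (C2) and the ring-fusion carbon C1 stand in an O–C–C–C row, the retron of an isoxazoline. C2–C3 hang on the fully substituted carbinol carbon C4 of the 14-membered ring, so they can be a terminal vinyl group, the only monosubstituted alkene of the precursor.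
4. 18 ⇒ aldehyde 3 (from (S)-linalool, brings C4) + 2-iodoalkene 13 (from 5-chloropent-1-yne) by Nozaki–Hiyama–Kishi coupling at C7–C8. The oxirane is set on the open chain by Shi epoxidation.
5. Order of ring formation: oxirane (step 9), carbocycle and isoxazoline together (step 11), isoxazoline opened (step 12), δ-lactone (step 13).

Key step: step 11

Remark (numbering): ring positions use cembrane numbering. C1 = ring-fusion CH, C2 = lactone CH2, C3 = CH–O, C4 = C(CH3)OH, C7 = CHOH, C8 = C(=CH2), C11/C12 = oxirane CH/C(CH3), C15 = CH(CH3), C16 = C=O. The target is 1R,3R,4S,7S,11S,12S,15S.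
Assumption: (S)-(+)-linalool of high enantiomeric purity is taken as commercial. The same alcohol is otherwise available from geraniol by Sharpless epoxidation and reductive opening of the derived epoxy iodide.

Step 1
Reactants: 1 (S)-(+)-linalool
Product: 2 (3S)-3,7-dimethyl-3-[(triethylsilyl)oxy]octa-1,6-diene
Conditions: TESOTf, 2,6-lutidine, CH2Cl2, −78 to 0 °C
Reagents that add atoms: triethylsilyl triflate, CC[Si](CC)(CC)OS(=O)(=O)C(F)(F)F
Why: Silyl triflate silylation (silyl ether protection) should cap the hindered tertiary allylic alcohol without touching C4, and the bulky ether is the group that later steers the cycloaddition.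

Step 2
Reactants: 2 (3S)-3,7-dimethyl-3-[(triethylsilyl)oxy]octa-1,6-diene
Product: 3 (4S)-4-methyl-4-[(triethylsilyl)oxy]hex-5-enal
Conditions: O3, CH2Cl2, Sudan Red 7B as end-point dye, −78 °C; then Me2S, −78 °C to rt
Reagents that add atoms: ozone, [O-][O+]=O
Why: Ozonolysis with reductive work-up, stopped at the colour change of the dye, should cleave only the electron-rich trisubstituted alkene and leave the slower monosubstituted vinyl group beside the silyl ether.

Step 3
Reactants: 4 5-chloropent-1-yne
Product: 7 (2E)-6-chloro-3-methylhex-2-en-1-ol, via alkenylalane 5 (not isolated), via lithium alanate 6 (not isolated)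
Conditions: Me3Al, Cp2ZrCl2 (0.25 equiv), CH2Cl2, 0 °C to rt; volatiles removed; n-BuLi, THF, −78 °C; (CH2O)n, rt
Reagents that add atoms: trimethylaluminium, C[Al](C)C; formaldehyde (as paraformaldehyde), C=O
Why: Zirconium-catalysed carboalumination (Negishi carboalumination) adds methyl and aluminium syn to the terminal alkyne, and hydroxymethylation of the alanate with retention should therefore give the E-trisubstituted allylic alcohol, the chloride being inert because the aluminium-bearing carbon is trans to the chloropropyl chain.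

Step 4
Reactants: 7 (2E)-6-chloro-3-methylhex-2-en-1-ol
Product: 8 (2E)-1-bromo-6-chloro-3-methylhex-2-ene
Conditions: CBr4, PPh3, CH2Cl2, 0 °C
Reagents that add atoms: tetrabromomethane, BrC(Br)(Br)Br
Why: The Appel reaction converts the primary allylic alcohol into the bromide under neutral conditions by SN2 displacement of the oxyphosphonium group, so that alkene position and E geometry should be kept.

Step 5
Reactants: 8 (2E)-1-bromo-6-chloro-3-methylhex-2-ene; 9 1-(trimethylsilyl)propyne
Product: 11 (5E)-9-chloro-6-methylnon-5-en-1-yne, via silylated enyne 10 (not isolated)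
Conditions: 9, n-BuLi, THF, −78 to −20 °C; 8, −78 to 0 °C; then K2CO3 (cat.), MeOH, rt
Reagents that add atoms: none
Why: The propargylic lithium reagent should displace the allylic bromide by SN2 far faster than the primary chloride (propargylation of an allylic halide), and carbonate-catalysed methanolysis then removes the alkynyl silyl group in the same flask.

Step 6
Reactants: 11 (5E)-9-chloro-6-methylnon-5-en-1-yne
Product: 13 (5E)-9-chloro-2-iodo-6-methylnona-1,5-diene, via internal alkenylalane 12 (not isolated)
Conditions: DIBAL-H, Ni(dppp)Cl2 (3 mol %), THF, 0 °C to rt; then I2, THF, −78 to 0 °C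
Reagents that add atoms: iodine, II
Why: Nickel-catalysed hydroalumination with the dppp ligand places aluminium on the internal alkyne carbon, and iodinolysis of the C–Al bond with retention should give the 2-iodo-1-alkene while the trisubstituted alkene and the chloride stay untouched.

Step 7
Reactants: 13 (5E)-9-chloro-2-iodo-6-methylnona-1,5-diene; 3 (4S)-4-methyl-4-[(triethylsilyl)oxy]hex-5-enal
Product: 14 (3S,6S,10E)-14-chloro-3,11-dimethyl-7-methylidene-3-[(triethylsilyl)oxy]tetradeca-1,10-dien-6-ol
Conditions: CrCl2 (3 equiv), NiCl2 (2 mol %), valinol-derived N-[2-(4-isopropyl-4,5-dihydrooxazol-2-yl)-6-methylphenyl]methanesulfonamide (antipode for Re-face attack), Et3N, THF, rt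
Reagents that add atoms: none
Why: Nickel-catalysed formation of the alkenylchromium reagent and its aldehyde-selective addition (asymmetric Nozaki–Hiyama–Kishi coupling) should join the fragments without touching chloride, vinyl group or silyl ether, the chiral oxazoline–sulfonamide ligand on chromium directing attack to the Re face of 3 and so setting the carbinol centre (C7 of the ring, C6 of the chain name) as S.

Step 8
Reactants: 14 (3S,6S,10E)-14-chloro-3,11-dimethyl-7-methylidene-3-[(triethylsilyl)oxy]tetradeca-1,10-dien-6-ol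
Product: 15 (3S,6S,10E)-6-[(tert-butyldimethylsilyl)oxy]-14-chloro-3,11-dimethyl-7-methylidene-3-[(triethylsilyl)oxy]tetradeca-1,10-diene
Conditions: TBSOTf, 2,6-lutidine, CH2Cl2, −78 °C
Reagents that add atoms: tert-butyldimethylsilyl triflate, CC(C)(C)[Si](C)(C)OS(=O)(=O)C(F)(F)F
Why: Silyl triflate silylation of the secondary allylic alcohol removes the last free hydroxy group, which is needed because the isocyanate of step 11 would otherwise carbamoylate it, and C7 is not affected.

Step 9
Reactants: 15 (3S,6S,10E)-6-[(tert-butyldimethylsilyl)oxy]-14-chloro-3,11-dimethyl-7-methylidene-3-[(triethylsilyl)oxy]tetradeca-1,10-diene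
Product: 16 (3S,6S,10S,11S)-6-[(tert-butyldimethylsilyl)oxy]-14-chloro-10,11-epoxy-3,11-dimethyl-7-methylidene-3-[(triethylsilyl)oxy]tetradec-1-ene
Conditions: 1,2:4,5-di-O-isopropylidene-β-L-erythro-2,3-hexodiulo-2,6-pyranose (0.3 equiv), Oxone, K2CO3, Bu4NHSO4, MeCN–dimethoxymethane/aq. Na2B4O7–EDTA buffer (pH 10.5), 0 °C
Reagents that add atoms: potassium peroxymonosulfate (active part of Oxone), [K+].[O-]S(=O)(=O)OO
Why: In the Shi epoxidation the chiral dioxirane reacts much faster with the E-trisubstituted alkene than with the monosubstituted and the 1,1-disubstituted alkenes, the L-fructose-derived ketone (spiro transition state) should deliver oxygen to the face that gives the S,S oxirane (ring C11 and C12), and syn addition to the E-alkene fixes the relative configuration.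

Step 10
Reactants: 16 (3S,6S,10S,11S)-6-[(tert-butyldimethylsilyl)oxy]-14-chloro-10,11-epoxy-3,11-dimethyl-7-methylidene-3-[(triethylsilyl)oxy]tetradec-1-ene
Product: 18 (3S,6S,10S,11S)-6-[(tert-butyldimethylsilyl)oxy]-10,11-epoxy-3,11-dimethyl-7-methylidene-14-nitro-3-[(triethylsilyl)oxy]tetradec-1-ene, via primary iodide 17 (not isolated)
Conditions: NaI, NaNO2, phloroglucinol, DMSO, 35 °C
Reagents that add atoms: sodium nitrite, [Na+].[O-]N=O
Why: Iodide exchange (Finkelstein reaction) turns the chloride into the more reactive iodide, which nitrite should displace through nitrogen (Kornblum nitroalkane synthesis) under neutral conditions that spare the oxirane and both silyl ethers, phloroglucinol intercepting nitrite ester.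

Step 11
Reactants: 18 (3S,6S,10S,11S)-6-[(tert-butyldimethylsilyl)oxy]-10,11-epoxy-3,11-dimethyl-7-methylidene-14-nitro-3-[(triethylsilyl)oxy]tetradec-1-ene
Product: 20 isoxazoline-bridged carbocycle (3R,4S,7S,11S,12S): cyclotetradecane ring C1–C14 whose C1 and C3 are joined by a =N–O– bridge (C1=N; O on C3; C2 is the CH2 of the 4,5-dihydroisoxazole); 4-methyl-4-OTES; 7-OTBS; 8-methylidene; 11,12-epoxide bearing the 12-methyl group, via nitrile oxide 19 (not isolated)
Conditions: PhNCO (3 equiv), Et3N (0.3 equiv), toluene, 70 °C; 18 added by syringe pump over 20 h (final concentration about 1 mM)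
Reagents that add atoms: none
Why: Phenyl isocyanate dehydrates the triethylamine-derived nitronate of 18 to nitrile oxide 19 (Mukaiyama–Hoshino method), whose C≡N+–O− unit adds in a concerted, asynchronous [3+2] cycloaddition across the vinyl group, so that the C1–C2 and O–C3 bonds form in the same event; the closest known reaction type is the intramolecular nitrile oxide–alkene cycloaddition, which has precedent for large rings. Two rings close at once: the 4,5-dihydroisoxazole by the cycloaddition itself and the 14-membered carbocycle in the bridged mode (dipole carbon to the terminal CH2, oxygen to the substituted carbon), which is the normal intermolecular regiochemistry and returns once the tether is long (eleven atoms here). The one new stereocentre, C3, is controlled by C4 through the inside-alkoxy effect: in the staggered transition state the silyloxy group sits inside, the C5 chain anti and the methyl group outside, which leads from 4S to 3R (O–C3 and O–C4 anti). The step needs site selectivity among the π-bonds and ring closure faster than furoxan formation: the vinyl group is the only monosubstituted alkene, the 1,1-disubstituted C8 alkene is screened by the neighbouring OTBS group and could only give strained eight- or nine-membered rings, the former trisubstituted alkene is already an inert oxirane, and slow addition keeps the nitrile oxide dilute. No hydroxy group is free, so the isocyanate has no other partner, and the neutral conditions spare oxirane and silyl ethers.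

Step 12
Reactants: 20 isoxazoline-bridged carbocycle
Product: 22 (3R,4S,7S,11S,12S)-7-[(tert-butyldimethylsilyl)oxy]-11,12-epoxy-3-hydroxy-4,12-dimethyl-8-methylidene-4-[(triethylsilyl)oxy]cyclotetradecan-1-one, via hydroxy imine 21 (not isolated)
Conditions: SmI2, B(OH)3, THF–H2O, rt
Reagents that add atoms: water, O
Why: Single-electron reduction by SmI2 cleaves the weak N–O bond and boric acid hydrolyses the resulting hydroxy imine (reductive isoxazoline opening to a β-hydroxy ketone), so that nitrogen leaves as ammonia while the O–C3 bond, C3 and the isolated oxirane and alkene should be kept.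

Step 13
Reactants: 22 (3R,4S,7S,11S,12S)-7-[(tert-butyldimethylsilyl)oxy]-11,12-epoxy-3-hydroxy-4,12-dimethyl-8-methylidene-4-[(triethylsilyl)oxy]cyclotetradecan-1-one; 23 (triphenylphosphoranylidene)ketene
Product: 25 α,β-unsaturated δ-lactone (3R,4S,7S,11S,12S): 5,6-dihydro-2H-pyran-2-one built on the carbocycle of 22 (C1=C15 double bond; C16(=O)–O–C3); 4-OTES; 7-OTBS; 8-methylidene; 11,12-epoxide, via ylide ester 24 (not isolated)
Conditions: toluene, 110 °C
Reagents that add atoms: none
Why: The C3 hydroxy group adds to the cumulated ylide to give a stabilised acyl ylide, which should close the six-membered ring by intramolecular Wittig olefination of the C1 ketone under neutral conditions that avoid β-elimination, the ring forcing the geometry with C2 and C16 cis on the new C1=C15 bond.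

Step 14
Reactants: 25 α,β-unsaturated δ-lactone
Product: 26 saturated δ-lactone (1R,3R,4S,7S,11S,12S): 25 with C1–H and C15H2; H-1 cis to H-3
Conditions: [(Ph3P)CuH]6, degassed toluene, H2O (5 equiv), rt
Reagents that add atoms: none
Why: Copper hydride conjugate reduction touches only the enoate, and hydride should reach C1 from the outer face of the bridged bicycle, anti to the C4 substituent on C3 (axial attack on the half-chair), which puts H-1 cis to H-3 and so gives 1R.

Step 15
Reactants: 26 saturated δ-lactone
Product: 27 bis-silyl ether of the target (1R,3R,4S,7S,11S,12S,15S): 26 with a methyl group on C15 trans to the C14 chain on C1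
Conditions: LDA, THF, −78 °C; MeI, DMPU, −78 to −40 °C
Reagents that add atoms: iodomethane, CI
Why: Alkylation of the lithium enolate of the lactone with iodomethane should occur anti to the C14 chain on the neighbouring C1, giving the trans (all-equatorial, 15S) lactone, which is also the thermodynamic epimer so that any minor isomer can be equilibrated with base.

Step 16
Reactants: 27 bis-silyl ether of the target
Product: 28 target CNP0262409.2 (1R,3R,4S,7S,11S,12S,15S)
Conditions: TBAF, AcOH, THF, 0 °C to rt
Reagents that add atoms: none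
Why: Fluoride-induced desilylation buffered with acetic acid should free the tertiary and the secondary allylic alcohol without opening the oxirane, moving the acyl group or epimerising C15.

**Compound list**
1 | (S)-(+)-linalool | C=C[C@@](C)(O)CCC=C(C)C | starting material
2 | (3S)-3,7-dimethyl-3-[(triethylsilyl)oxy]octa-1,6-diene | C=C[C@@](C)(O[Si](CC)(CC)CC)CCC=C(C)C | intermediate
3 | (4S)-4-methyl-4-[(triethylsilyl)oxy]hex-5-enal | C=C[C@@](C)(O[Si](CC)(CC)CC)CCC=O | intermediate
4 | 5-chloropent-1-yne | C#CCCCCl | starting material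
5 | [(1E)-5-chloro-2-methylpent-1-en-1-yl]dimethylalane (not isolated) | C[Al](C)/C=C(\C)CCCCl | intermediate
6 | lithium butyl[(1E)-5-chloro-2-methylpent-1-en-1-yl]dimethylalanate (not isolated) | [Li+].CCCC[Al-](C)(C)/C=C(\C)CCCCl | intermediate
7 | (2E)-6-chloro-3-methylhex-2-en-1-ol | OC/C=C(\C)CCCCl | intermediate
8 | (2E)-1-bromo-6-chloro-3-methylhex-2-ene | BrC/C=C(\C)CCCCl | intermediate
9 | 1-(trimethylsilyl)propyne | CC#C[Si](C)(C)C | starting material
10 | [(5E)-9-chloro-6-methylnon-5-en-1-yn-1-yl]trimethylsilane (not isolated) | C[Si](C)(C)C#CCC/C=C(\C)CCCCl | intermediate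
11 | (5E)-9-chloro-6-methylnon-5-en-1-yne | C#CCC/C=C(\C)CCCCl | intermediate
12 | [(5E)-9-chloro-6-methylnona-1,5-dien-2-yl]bis(2-methylpropyl)alane (not isolated) | C=C(CC/C=C(\C)CCCCl)[Al](CC(C)C)CC(C)C | intermediate
13 | (5E)-9-chloro-2-iodo-6-methylnona-1,5-diene | C=C(I)CC/C=C(\C)CCCCl | intermediate
14 | (3S,6S,10E)-14-chloro-3,11-dimethyl-7-methylidene-3-[(triethylsilyl)oxy]tetradeca-1,10-dien-6-ol | C=C(CC/C=C(\C)CCCCl)[C@@H](O)CC[C@](C)(O[Si](CC)(CC)CC)C=C | intermediate
15 | (3S,6S,10E)-6-[(tert-butyldimethylsilyl)oxy]-14-chloro-3,11-dimethyl-7-methylidene-3-[(triethylsilyl)oxy]tetradeca-1,10-diene | C=C(CC/C=C(\C)CCCCl)[C@@H](O[Si](C)(C)C(C)(C)C)CC[C@](C)(O[Si](CC)(CC)CC)C=C | intermediate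
16 | (3S,6S,10S,11S)-6-[(tert-butyldimethylsilyl)oxy]-14-chloro-10,11-epoxy-3,11-dimethyl-7-methylidene-3-[(triethylsilyl)oxy]tetradec-1-ene | C=C(CC[C@@H]1O[C@@]1(C)CCCCl)[C@@H](O[Si](C)(C)C(C)(C)C)CC[C@](C)(O[Si](CC)(CC)CC)C=C | intermediate
17 | 14-iodo analogue of 16 (not isolated) | C=C(CC[C@@H]1O[C@@]1(C)CCCI)[C@@H](O[Si](C)(C)C(C)(C)C)CC[C@](C)(O[Si](CC)(CC)CC)C=C | intermediate
18 | 14-nitro analogue of 16 | C=C(CC[C@@H]1O[C@@]1(C)CCC[N+](=O)[O-])[C@@H](O[Si](C)(C)C(C)(C)C)CC[C@](C)(O[Si](CC)(CC)CC)C=C | intermediate
19 | (4S,5S,9S,12S)-9-[(tert-butyldimethylsilyl)oxy]-4,5-epoxy-4,12-dimethyl-8-methylidene-12-[(triethylsilyl)oxy]tetradec-13-enenitrile oxide (not isolated) | C=C(CC[C@@H]1O[C@@]1(C)CCC#[N+][O-])[C@@H](O[Si](C)(C)C(C)(C)C)CC[C@](C)(O[Si](CC)(CC)CC)C=C | intermediate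
20 | isoxazoline-bridged 14-membered carbocycle, 3R,4S,7S,11S,12S (C1=N–O–C3) | C=C1CC[C@@H]2O[C@@]2(C)CCC2=NO[C@H](C2)[C@@](C)(O[Si](CC)(CC)CC)CC[C@@H]1O[Si](C)(C)C(C)(C)C | intermediate
21 | β-hydroxy imine, the C1=NH analogue of 22 (not isolated) | C=C1CC[C@@H]2O[C@@]2(C)CCC(=N)C[C@@H](O)[C@@](C)(O[Si](CC)(CC)CC)CC[C@@H]1O[Si](C)(C)C(C)(C)C | intermediate
22 | (3R,4S,7S,11S,12S)-7-[(tert-butyldimethylsilyl)oxy]-11,12-epoxy-3-hydroxy-4,12-dimethyl-8-methylidene-4-[(triethylsilyl)oxy]cyclotetradecan-1-one | C=C1CC[C@@H]2O[C@@]2(C)CCC(=O)C[C@@H](O)[C@@](C)(O[Si](CC)(CC)CC)CC[C@@H]1O[Si](C)(C)C(C)(C)C | intermediate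
23 | (triphenylphosphoranylidene)ketene | O=C=C=P(c1ccccc1)(c1ccccc1)c1ccccc1 | starting material
24 | (triphenylphosphoranylidene)acetate of the C3 hydroxy group of 22 (not isolated) | C=C1CC[C@@H]2O[C@@]2(C)CCC(=O)C[C@@H](OC(=O)C=P(c2ccccc2)(c2ccccc2)c2ccccc2)[C@@](C)(O[Si](CC)(CC)CC)CC[C@@H]1O[Si](C)(C)C(C)(C)C | intermediate
25 | α,β-unsaturated δ-lactone, 3R,4S,7S,11S,12S (C1=C15, C16(=O)–O–C3) | C=C1CC[C@@H]2O[C@@]2(C)CCC2=CC(=O)O[C@H](C2)[C@@](C)(O[Si](CC)(CC)CC)CC[C@@H]1O[Si](C)(C)C(C)(C)C | intermediate
26 | saturated δ-lactone without the C15 methyl group, 1R,3R,4S,7S,11S,12S | C=C1CC[C@@H]2O[C@@]2(C)CC[C@@H]2C[C@@H](OC(=O)C2)[C@@](C)(O[Si](CC)(CC)CC)CC[C@@H]1O[Si](C)(C)C(C)(C)C | intermediate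
27 | 4-O-TES, 7-O-TBS ether of the target, 1R,3R,4S,7S,11S,12S,15S | C=C1CC[C@@H]2O[C@@]2(C)CC[C@@H]2C[C@@H](OC(=O)[C@H]2C)[C@@](C)(O[Si](CC)(CC)CC)CC[C@@H]1O[Si](C)(C)C(C)(C)C | intermediate
28 | CNP0262409.2 | C=C1CC[C@@H]2O[C@@]2(C)CC[C@@H]2C[C@@H](OC(=O)[C@H]2C)[C@@](C)(O)CC[C@@H]1O | target

**Step count and risks**
Total step count: 16. Longest linear sequence: 14 steps (steps 3 to 16, from 4).

Step 11 (most at risk). Dimerisation of the nitrile oxide to the furoxan, or intermolecular cycloaddition, may outrun closure of the large ring. The facial bias at the vinyl group may also be weak, because the methyl group and the chain on C4 differ little in size.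
The fallback sets out from 13 and 2 and comes back at 20. The cycloaddition is run between two fragments, and the carbocycle is closed at C7–C8 instead.
- Shi epoxidation of 13 with the same ketone should give the epoxy iodoalkene F1.
- NaI/NaNO2 in DMSO should give the nitro compound F2.
- PhNCO/Et3N with an excess of 2 should give the open-chain isoxazoline F3, since only the vinyl group of 2 reacts.
- Dye-controlled ozonolysis of the remaining trisubstituted alkene should give the aldehyde F4.
- An intramolecular Nozaki–Hiyama–Kishi reaction (CrCl2, NiCl2 cat., THF–DMSO, high dilution) should give the macrocyclic allylic alcohol F5.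
- TBSOTf/2,6-lutidine then leads to 20.

Step 13. Addition of the hindered C3 alcohol to the cumulated ylide may be slow. The stabilised ylide may fail to engage the dialkyl ketone, so that thermal loss of the β-oxygen function takes over.
The fallback sets out from 22 and comes back at 25. The ring is closed by carbonyl addition instead of olefination.
- Bromoacetyl bromide/pyridine should give the bromoacetate F6.
- SmI2 (THF, −78 °C) should close the ring by an intramolecular Reformatsky reaction to the β-hydroxy lactone F7.
- Dehydration (MsCl, Et3N, then DBU) should give the conjugated lactone 25.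

Step 7. The ligand may give poor facial selectivity on the unbranched aldehyde, or the ligated chromium reagent may couple slowly.
The fallback sets out from 13 and 3 and comes back at 14. The carbinol centre is set by reduction instead of addition.
- The ligand-free Nozaki–Hiyama–Kishi coupling gives 14 together with its carbinol epimer F8.
- Dess–Martin oxidation of the mixture should give the α-methylene ketone F9.
- Corey–Bakshi–Shibata reduction with the (R)-methyl oxazaborolidine and BH3·SMe2 should return 14.

Further compounds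
F1 | step 11 | (2S,3S)-2-(3-chloropropyl)-3-(3-iodobut-3-en-1-yl)-2-methyloxirane | C=C(I)CC[C@@H]1O[C@@]1(C)CCCCl
F2 | step 11 | (2S,3S)-3-(3-iodobut-3-en-1-yl)-2-methyl-2-(3-nitropropyl)oxirane | C=C(I)CC[C@@H]1O[C@@]1(C)CCC[N+](=O)[O-]
F3 | step 11 | open-chain isoxazoline from the nitrile oxide of F2 and the vinyl group of 2 (5R on the isoxazoline, S at the silyloxy carbon, S,S oxirane) | C=C(I)CC[C@@H]1O[C@@]1(C)CCC1=NO[C@H](C1)[C@@](C)(O[Si](CC)(CC)CC)CCC=C(C)C
F4 | step 11 | aldehyde from cleavage of the trisubstituted alkene of F3 | C=C(I)CC[C@@H]1O[C@@]1(C)CCC1=NO[C@H](C1)[C@@](C)(O[Si](CC)(CC)CC)CCC=O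
F5 | step 11 | 7-hydroxy analogue of 20 (3R,4S,7S,11S,12S) | C=C1CC[C@@H]2O[C@@]2(C)CCC2=NO[C@H](C2)[C@@](C)(O[Si](CC)(CC)CC)CC[C@@H]1O
F6 | step 13 | bromoacetate of the C3 hydroxy group of 22 | C=C1CC[C@@H]2O[C@@]2(C)CCC(=O)C[C@@H](OC(=O)CBr)[C@@](C)(O[Si](CC)(CC)CC)CC[C@@H]1O[Si](C)(C)C(C)(C)C
F7 | step 13 | β-hydroxy δ-lactone (tertiary alcohol at C1, configuration at C1 open) | C=C1CC[C@@H]2O[C@@]2(C)CCC2(O)C[C@@H](OC(=O)C2)[C@@](C)(O[Si](CC)(CC)CC)CC[C@@H]1O[Si](C)(C)C(C)(C)C
F8 | step 7 | (3S,6R,10E)-epimer of 14 | C=C(CC/C=C(\C)CCCCl)[C@H](O)CC[C@](C)(O[Si](CC)(CC)CC)C=C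
F9 | step 7 | (3S,10E)-14-chloro-3,11-dimethyl-7-methylidene-3-[(triethylsilyl)oxy]tetradeca-1,10-dien-6-one | C=C(CC/C=C(\C)CCCCl)C(=O)CC[C@](C)(O[Si](CC)(CC)CC)C=C
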